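The rate constants were chosen freely; the result is computed.

**An easy step.** The easy count is a catalyst at full speed, and the flask comes first.

    precatalyst → enzyme (k1 = 0.066 s⁻¹)
    target ⇌ isomer of the product (K2 = 0.67, k2 = 0.0083 s⁻¹)
    complex → enzyme + target (k3 = 200 s⁻¹)
    starting material + enzyme ⇌ complex (K4 = 120 M⁻¹, k4 = 1.3 × 10⁶ M⁻¹ s⁻¹)

the same everywhere: precatalyst 0.01 mol%

| charge | starting material | time | remark |
|---|---|---|---|
| Monday's | 17 mM | 2.0 min | everything together in a closed stirred flask, run for 2.0 min |
| Sunday's | 17 mM (fed, over 2.00 min) | 2.0 min | a stirred flask in which starting material is dosed at a steady rate over 2.00 min without added volume, worked up at 2.0 min |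
| Saturday's | 17 mM |  | one stirred flow tank at steady state, fed with the mixture as stated, mean residence time 2.0 min |

* the set-up with the highest amount of target at the outlet or at the end, in percent of the starting material put in ("none" if the first two lie within 2 percentage points) (Monday's / Sunday's / Saturday's / none)
* amount of target at the outlet or at the end, in percent of the starting material put in, Monday's
* amount of target at the outlet or at the end, in percent of the starting material put in, Sunday's
* amount of target at the outlet or at the end, in percent of the starting material put in, Saturday's

- the stated concentrations are those of everything mixed, before any reaction; amounts are the same in each set-up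
- the feed brings no volume worth counting
- run time (Monday's): 2.0 min

**Bench rule.** Precatalyst becomes enzyme with a mean lag of 0.253 min. Complex releases target with 200 s⁻¹, so at a loading of 0.01 mol% the full charge needs 0.833 min at full speed. Monday's flask should then finish near 1.09 min, well inside 2.0 min.

**The border.** Full speed needs enzyme held as complex. The ratio that tells is the equilibrium constant of binding times the charge, 2.0, which is not large. At the start 67.1 % of the working catalyst is bound, and less as starting material falls. Complex falls apart faster than it releases target, so binding stays near equilibrium. Well below 8.33 mM of starting material the rate turns pseudo-first-order, and logarithms take over.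

**Decade time.** The decade time is the time this first-order tail needs to cut starting material by a factor 10: 0.940 min. With binding at equilibrium, the time needed is the lag, plus the converted share times the full-speed time, plus the decades fallen times the decade time.

**Own reckoning.** For Monday's flask, reaching 10.0 % left takes 1.94 min, just under 2.0 min. So a little less than that should remain. Target then passes on to isomer of the product, whose equilibrium leaves target 59.9 % of the converted material. Monday's target should therefore lie between 53.9 % and 90.0 %. In Sunday's flask the mean portion spends 1.00 min inside, against 2.0 min in Monday's. Saturday's tank works at its outlet level, below the charge. This reckoning therefore ranks Monday's first.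

**Result.** The forecast gives Monday's as best, with 65.9 %, 53.1 % and 52.6 %, on the ground that “the batch keeps the starting material high”. The simulation gives 65.9 % for Monday's, 53.1 % for Sunday's and 52.6 % for Saturday's, so Monday's leads. At 2.00 min Monday's flask holds 9.23 % of starting material. Left until 20.0 min, Monday's flask holds 59.9 % of target, less than at 2.0 min.

**Thinner catalyst.** Monday's flask is run again with 0.004 mol% of precatalyst. The lag stays, the decade time stretches to 2.35 min, and the full-speed time to 2.08 min. A fall to 50.0 % left is 0.301 of a decade and needs 2.00 min. At 2.00 min that flask holds 50 % of starting material and 37.4 % of target.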